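**Retrosynthetic overview**

- The route rests on C4 of the flavonol: a lone carbonyl carbon between C4a of ring A and the C3–C2 unit that carries ring B. It is brought in as carbon monoxide, so C4a–C4 and C4–C3 are both formed in one palladium-catalysed carbonylative alkynylation of ring A iodide 4 with ring B arylacetylene 9.
- Iodide 4 comes from 1,3,5-tris(benzyloxy)benzene by dibromination, double Suzuki methylation and iodination of the last free carbon. Alkyne 9 comes from methyl 4-O-methylgallate by benzylation, reduction, oxidation and Ohira–Bestmann homologation.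
- Rings A and B are bought as arenes. Ring C is the only ring formed and is closed last, at O1–C2, by 6-endo iodocyclisation of alkynone 11 with loss of one ortho benzyl group.
- The C3–I bond is then turned into C3–OH (iodine–magnesium exchange, borylation, peroxide oxidation), and hydrogenolysis of four benzyl ethers ends the route. The target has no stereocentre.

Key step: step 8

Assumption: 1,3,5-tris(benzyloxy)benzene (1), the tribenzyl ether of phloroglucinol, is taken as a catalogue compound; the two C-methyl groups are attached by cross-coupling because C-methylation and O-benzylation of free phloroglucinol both suffer from competing C-alkylation.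

**Route**

Step 1
Reactants: 1 1,3,5-tris(benzyloxy)benzene
Product: 2 1,3,5-tris(benzyloxy)-2,4-dibromobenzene
Conditions: NBS (2.05 equiv), CH2Cl2, 0 °C to rt, dark
Reagents that add atoms: N-bromosuccinimide, O=C1CCC(=O)N1Br
Why: Electrophilic aromatic bromination; the three free ring carbons are equivalent and each is activated by three benzyloxy groups, so any two substitutions give the same dibromide, and two equivalents at low temperature should hold back the third.

Step 2
Reactants: 2 1,3,5-tris(benzyloxy)-2,4-dibromobenzene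
Product: 3 1,3,5-tris(benzyloxy)-2,4-dimethylbenzene
Conditions: MeB(OH)2 (4 equiv), Pd(OAc)2 (5 mol %), SPhos (10 mol %), K3PO4, toluene/H2O, 100 °C
Reagents that add atoms: methylboronic acid, CB(O)O
Why: Twofold Suzuki–Miyaura methylation; the SPhos-ligated palladium catalyst is suited to aryl bromides with two ortho alkoxy groups, and benzyl ethers are inert under these conditions.

Step 3
Reactants: 3 1,3,5-tris(benzyloxy)-2,4-dimethylbenzene
Product: 4 1,3,5-tris(benzyloxy)-2-iodo-4,6-dimethylbenzene
Conditions: NIS (1.1 equiv), TFA (cat.), MeCN, 0 °C to rt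
Reagents that add atoms: N-iodosuccinimide, O=C1CCC(=O)N1I
Why: Electrophilic aromatic iodination at the only unsubstituted ring carbon, which lies ortho to two and para to one benzyloxy group, so the regiochemistry is fixed by the substrate.

Step 4
Reactants: 5 methyl 3,5-dihydroxy-4-methoxybenzoate
Product: 6 methyl 3,5-bis(benzyloxy)-4-methoxybenzoate
Conditions: BnBr (2.4 equiv), K2CO3, DMF, 60 °C
Reagents that add atoms: benzyl bromide, BrCc1ccccc1
Why: Williamson ether synthesis on two phenols whose ring is deactivated by the ester, so O-alkylation should be clean.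

Step 5
Reactants: 6 methyl 3,5-bis(benzyloxy)-4-methoxybenzoate
Product: 7 [3,5-bis(benzyloxy)-4-methoxyphenyl]methanol
Conditions: LiAlH4, THF, 0 °C to rt
Reagents that add atoms: none
Why: Hydride reduction of the aryl ester to the benzylic alcohol, chosen over a partial reduction because stopping an aryl ester at the aldehyde is unreliable.

Step 6
Reactants: 7 [3,5-bis(benzyloxy)-4-methoxyphenyl]methanol
Product: 8 3,5-bis(benzyloxy)-4-methoxybenzaldehyde
Conditions: MnO2, CH2Cl2, rt
Reagents that add atoms: none
Why: MnO2 oxidation of a benzylic alcohol, which stops at the aldehyde and leaves the benzyl and methyl ethers alone.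

Step 7
Reactants: 8 3,5-bis(benzyloxy)-4-methoxybenzaldehyde
Product: 9 1,3-bis(benzyloxy)-5-ethynyl-2-methoxybenzene
Conditions: dimethyl (1-diazo-2-oxopropyl)phosphonate, K2CO3, MeOH/THF, rt
Reagents that add atoms: dimethyl (1-diazo-2-oxopropyl)phosphonate, CC(=O)C(=[N+]=[N-])P(=O)(OC)OC
Why: Seyferth–Gilbert homologation in the Ohira–Bestmann form; methanolysis releases the diazomethylphosphonate anion, which olefinates the aldehyde, and loss of dinitrogen with a 1,2-hydrogen shift gives the terminal alkyne.

Step 8
Reactants: 4 1,3,5-tris(benzyloxy)-2-iodo-4,6-dimethylbenzene; 9 1,3-bis(benzyloxy)-5-ethynyl-2-methoxybenzene; 10 carbon monoxide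
Product: 11 3-[3,5-bis(benzyloxy)-4-methoxyphenyl]-1-[2,4,6-tris(benzyloxy)-3,5-dimethylphenyl]prop-2-yn-1-one
Conditions: PdCl2(PPh3)2 (5 mol %), CuI (5 mol %), Et3N (3 equiv), THF, CO (5 bar), 50 °C, slow addition of 9
Reagents that add atoms: none
Why: PdCl2(PPh3)2 (divalent palladium) is reduced in the flask to zerovalent palladium, which adds oxidatively to the C–I bond of 4; migratory insertion of CO gives the aroyl–palladium iodide (C4a–C4), the copper acetylide formed from 9, CuI (monovalent copper) and Et3N transmetalates, and reductive elimination forms C4–C3 and returns zerovalent palladium. The closest known reaction is the carbonylative Sonogashira coupling of aryl iodides with terminal arylacetylenes to 1,3-diarylpropynones. No ring is closed and no stereocentre is created. The selectivity needed is acyl coupling over direct alkynylation: the two ortho benzyloxy groups crowd the aryl–palladium centre so the bulky copper acetylide is transferred slowly there, whereas the small CO ligand inserts readily and moves the metal one atom away from the congestion, and CO pressure with slow alkyne addition adds to this bias. Regiochemistry on ring A is not in question because iodine sits on the only carbon of 4 not otherwise substituted, and the tertiary amine base cannot add to the ynone as a secondary amine would.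

Step 9
Reactants: 11 3-[3,5-bis(benzyloxy)-4-methoxyphenyl]-1-[2,4,6-tris(benzyloxy)-3,5-dimethylphenyl]prop-2-yn-1-one
Product: 12 5,7-bis(benzyloxy)-2-[3,5-bis(benzyloxy)-4-methoxyphenyl]-3-iodo-6,8-dimethyl-4H-chromen-4-one
Conditions: ICl (1.2 equiv), CH2Cl2, −78 °C to 0 °C; aq Na2S2O3
Reagents that add atoms: iodine monochloride, ClI
Why: Electrophilic iodocyclisation of an ortho-alkoxyaryl ynone (Larock type); iodonium activation of the alkyne is followed by anti 6-endo-dig attack of an ortho benzyloxy oxygen on the aryl-bearing alkyne carbon (O1–C2), chloride removes the benzyl group from the oxonium ion as benzyl chloride, and because ring A of 11 is symmetric either ortho ether gives the same 3-iodoflavone.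

Step 10
Reactants: 12 5,7-bis(benzyloxy)-2-[3,5-bis(benzyloxy)-4-methoxyphenyl]-3-iodo-6,8-dimethyl-4H-chromen-4-one
Product: 15 5,7-bis(benzyloxy)-2-[3,5-bis(benzyloxy)-4-methoxyphenyl]-3-hydroxy-6,8-dimethyl-4H-chromen-4-one, via 3-chloromagnesio flavone 13 (not isolated), via 3-pinacolboryl flavone 14 (not isolated)
Conditions: iPrMgCl·LiCl (1.1 equiv), THF, −40 °C; iPrOBpin, −40 to 0 °C; 30 % aq H2O2, pH 7 phosphate buffer, 0 °C to rt
Reagents that add atoms: hydrogen peroxide, OO
Why: Iodine–magnesium exchange at the alkenyl iodide gives a C3-metallated flavone of the kind used in the established metallation–borylation–oxidation route from flavones to flavonols; trapping with the borate ester and peroxide-induced 1,2-migration of C3 from boron to oxygen should place the hydroxyl group at C3 only.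

Step 11
Reactants: 15 5,7-bis(benzyloxy)-2-[3,5-bis(benzyloxy)-4-methoxyphenyl]-3-hydroxy-6,8-dimethyl-4H-chromen-4-one
Product: 16 3,5,7-trihydroxy-2-(3,5-dihydroxy-4-methoxyphenyl)-6,8-dimethyl-4H-chromen-4-one (6,8-di-C-methylmyricetin 4'-methyl ether)
Conditions: H2 (1 atm), 10 % Pd/C, THF/MeOH, rt
Reagents that add atoms: none
Why: Catalytic hydrogenolysis of the four benzyl ethers; the methyl ether, the C-methyl groups and the C2=C3 bond of the flavonol (a vinylogous ester) should be untouched.

**Compound list**

1 | 1,3,5-tris(benzyloxy)benzene | c1ccc(COc2cc(OCc3ccccc3)cc(OCc3ccccc3)c2)cc1 | starting material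
2 | 1,3,5-tris(benzyloxy)-2,4-dibromobenzene | Brc1c(OCc2ccccc2)cc(OCc2ccccc2)c(Br)c1OCc1ccccc1 | intermediate
3 | 1,3,5-tris(benzyloxy)-2,4-dimethylbenzene | Cc1c(OCc2ccccc2)cc(OCc2ccccc2)c(C)c1OCc1ccccc1 | intermediate
4 | 1,3,5-tris(benzyloxy)-2-iodo-4,6-dimethylbenzene | Cc1c(OCc2ccccc2)c(C)c(OCc2ccccc2)c(I)c1OCc1ccccc1 | intermediate
5 | methyl 3,5-dihydroxy-4-methoxybenzoate | COC(=O)c1cc(O)c(OC)c(O)c1 | starting material
6 | methyl 3,5-bis(benzyloxy)-4-methoxybenzoate | COC(=O)c1cc(OCc2ccccc2)c(OC)c(OCc2ccccc2)c1 | intermediate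
7 | [3,5-bis(benzyloxy)-4-methoxyphenyl]methanol | COc1c(OCc2ccccc2)cc(CO)cc1OCc1ccccc1 | intermediate
8 | 3,5-bis(benzyloxy)-4-methoxybenzaldehyde | COc1c(OCc2ccccc2)cc(C=O)cc1OCc1ccccc1 | intermediate
9 | 1,3-bis(benzyloxy)-5-ethynyl-2-methoxybenzene | C#Cc1cc(OCc2ccccc2)c(OC)c(OCc2ccccc2)c1 | intermediate
10 | carbon monoxide | [C-]#[O+] | starting material
11 | 3-[3,5-bis(benzyloxy)-4-methoxyphenyl]-1-[2,4,6-tris(benzyloxy)-3,5-dimethylphenyl]prop-2-yn-1-one | Cc1c(OCc2ccccc2)c(C)c(OCc2ccccc2)c(C(=O)C#Cc2cc(OCc3ccccc3)c(OC)c(OCc3ccccc3)c2)c1OCc1ccccc1 | intermediate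
12 | 5,7-bis(benzyloxy)-2-[3,5-bis(benzyloxy)-4-methoxyphenyl]-3-iodo-6,8-dimethyl-4H-chromen-4-one | COc1c(OCc2ccccc2)cc(-c2oc3c(C)c(OCc4ccccc4)c(C)c(OCc4ccccc4)c3c(=O)c2I)cc1OCc1ccccc1 | intermediate
13 | [5,7-bis(benzyloxy)-2-[3,5-bis(benzyloxy)-4-methoxyphenyl]-6,8-dimethyl-4-oxo-4H-chromen-3-yl]magnesium chloride (not isolated) | COc1c(OCc2ccccc2)cc(-c2oc3c(C)c(OCc4ccccc4)c(C)c(OCc4ccccc4)c3c(=O)c2[Mg]Cl)cc1OCc1ccccc1 | intermediate
14 | 5,7-bis(benzyloxy)-2-[3,5-bis(benzyloxy)-4-methoxyphenyl]-6,8-dimethyl-3-(4,4,5,5-tetramethyl-1,3,2-dioxaborolan-2-yl)-4H-chromen-4-one (not isolated) | COc1c(OCc2ccccc2)cc(-c2oc3c(C)c(OCc4ccccc4)c(C)c(OCc4ccccc4)c3c(=O)c2B5OC(C)(C)C(C)(C)O5)cc1OCc1ccccc1 | intermediate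
15 | 5,7-bis(benzyloxy)-2-[3,5-bis(benzyloxy)-4-methoxyphenyl]-3-hydroxy-6,8-dimethyl-4H-chromen-4-one | COc1c(OCc2ccccc2)cc(-c2oc3c(C)c(OCc4ccccc4)c(C)c(OCc4ccccc4)c3c(=O)c2O)cc1OCc1ccccc1 | intermediate
16 | 3,5,7-trihydroxy-2-(3,5-dihydroxy-4-methoxyphenyl)-6,8-dimethyl-4H-chromen-4-one | COc1c(O)cc(-c2oc3c(C)c(O)c(C)c(O)c3c(=O)c2O)cc1O | target

**Step count**

Total: 11 steps. Longest linear sequence: 8 steps (5 to 16 through steps 4, 5, 6, 7, 8, 9, 10 and 11).

**Steps most likely to fail**

Step 8 (carbonylative coupling). Three processes may intrude: direct alkynylation without CO uptake, sluggish oxidative addition into the crowded, electron-rich C–I bond, and oxidative dimerisation of the alkyne. The fallback sets out from 3 and 9 and comes back at 11, using a formyl carbon in place of carbon monoxide. Vilsmeier–Haack formylation of 3 (POCl3, DMF, 0 to 60 °C) at its one free carbon should give 2,4,6-tris(benzyloxy)-3,5-dimethylbenzaldehyde F1. The lithium acetylide of 9 (n-BuLi, THF, −78 °C) should add to F1 to give racemic 3-[3,5-bis(benzyloxy)-4-methoxyphenyl]-1-[2,4,6-tris(benzyloxy)-3,5-dimethylphenyl]prop-2-yn-1-ol F2. Oxidation of F2 with MnO2 in CH2Cl2 removes the stereocentre and should deliver 11.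

Step 10 (exchange, borylation, oxidation). The C3-metallated chromone may open by β-elimination of the aryloxide, the Grignard reagent may add to the C4 carbonyl, or the C3 anion may be protonated before boron is attached. The fallback sets out from 12 and comes back at 15, placing the oxygen by epoxidation instead of through a carbon–metal bond. Hydrodeiodination of 12 (Pd(OAc)2, PPh3, HCO2Na, DMF, 80 °C) should give 5,7-bis(benzyloxy)-2-[3,5-bis(benzyloxy)-4-methoxyphenyl]-6,8-dimethyl-4H-chromen-4-one F3. Dimethyldioxirane in acetone/CH2Cl2 at 0 °C should epoxidise the C2=C3 bond to the racemic 2,3-epoxide of that flavone F4. With a trace of p-TsOH, F4 opens and tautomerises to 15.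

Step 9 (iodocyclisation). Electrophilic iodination of the electron-rich ring B may compete with activation of the alkyne, or I–Cl may add across the triple bond without ring closure. The fallback sets out from 11 and comes back at 15, closing ring C through a free phenol instead of an iodonium ion. BCl3 (1.1 equiv, CH2Cl2, −78 °C) should remove one of the two equivalent benzyl groups ortho to the ketone through the boron chelate, giving 1-[2,4-bis(benzyloxy)-6-hydroxy-3,5-dimethylphenyl]-3-[3,5-bis(benzyloxy)-4-methoxyphenyl]prop-2-yn-1-one F5. Et2NH in EtOH under reflux (conjugate addition, then 6-endo addition–elimination by the phenol) should close F5 to the flavone F3 described above. Dimethyldioxirane then carries F3 through the epoxide F4 to 15 as in the preceding fallback.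

**Further compounds**

F1 | step 8 | 2,4,6-tris(benzyloxy)-3,5-dimethylbenzaldehyde | Cc1c(OCc2ccccc2)c(C)c(OCc2ccccc2)c(C=O)c1OCc1ccccc1
F2 | step 8 | racemic 3-[3,5-bis(benzyloxy)-4-methoxyphenyl]-1-[2,4,6-tris(benzyloxy)-3,5-dimethylphenyl]prop-2-yn-1-ol | Cc1c(OCc2ccccc2)c(C)c(OCc2ccccc2)c(C(O)C#Cc2cc(OCc3ccccc3)c(OC)c(OCc3ccccc3)c2)c1OCc1ccccc1
F3 | step 10 | 5,7-bis(benzyloxy)-2-[3,5-bis(benzyloxy)-4-methoxyphenyl]-6,8-dimethyl-4H-chromen-4-one | COc1c(OCc2ccccc2)cc(-c2cc(=O)c3c(OCc4ccccc4)c(C)c(OCc4ccccc4)c(C)c3o2)cc1OCc1ccccc1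
F4 | step 10 | racemic 2,3-epoxide (cis-fused oxirane across C2–C3) of 5,7-bis(benzyloxy)-2-[3,5-bis(benzyloxy)-4-methoxyphenyl]-6,8-dimethylchroman-4-one | COc1c(OCc2ccccc2)cc(C23Oc4c(C)c(OCc5ccccc5)c(C)c(OCc5ccccc5)c4C(=O)C2O3)cc1OCc1ccccc1
F5 | step 9 | 1-[2,4-bis(benzyloxy)-6-hydroxy-3,5-dimethylphenyl]-3-[3,5-bis(benzyloxy)-4-methoxyphenyl]prop-2-yn-1-one | Cc1c(O)c(C(=O)C#Cc2cc(OCc3ccccc3)c(OC)c(OCc3ccccc3)c2)c(OCc2ccccc2)c(C)c1OCc1ccccc1
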